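# Target: proposed semisynthesis from genipin

**Retrosynthetic overview**
- The target is an iridoid (cyclopenta[c]pyran) in the genipin series. Both rings and the C5/C9 cis ring fusion already exist in commercial genipin (1), so no ring has to be built.
- Late steps: remove the C10 silyl group ← β-selective acylation of the C1 lactol with isovalerate ← acetylation of C7-OH and isovalerylation of C11-OH ← DIBAL reduction of the C11 methyl ester.
- The C7β-OH/C8α-OH/C10-CH2OH array comes from β-face epoxidation of C7=C8 followed by a Payne rearrangement/hydrolysis. The alkene oxidation must be done while the C4 ester still deactivates the C3=C4 enol ether.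

**Iridoid numbering used below:** C1 is the acetal carbon and O2 is the ring oxygen. C3=C4 is the enol ether, and C11 is the carbon on C4. C5 and C9 are the ring-fusion carbons. C6 is CH2, C7 is CH(OAc), and C8 carries OH and C10 (CH2OH).

**Assumptions**
- Peracid attacks the C7=C8 alkene from the convex β-face, the same face as H5/H9.
- Acylation of the equilibrating C1 lactol gives mainly the β-acylal, trans to C8. Any α-anomer is removed by chromatography.
- Genipin (1) is taken as commercially available.

---

## Route

**Step 1**
- Reactants: 1 genipin; 2 tert-butyldimethylsilyl chloride (TBSCl)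
- Product: 3, 1β,10-bis-O-TBS genipin
- Conditions: TBSCl (2.5 equiv), imidazole, DMF, 25 °C
- Reagents that add atoms: TBSCl, CC(C)(C)[Si](C)(C)Cl
- Why: Silylation protects the lactol from hydride and base and blocks C10. The C1 configuration is only carried through and is set in Step 10.

**Step 2**
- Reactants: 3
- Product: 4, 1β-O-TBS genipin with free C10-OH
- Conditions: PPTS (0.3 equiv), MeOH/CH2Cl2 1:1, 25 °C
- Reagents that add atoms: none
- Why: Acid methanolysis cleaves the unhindered primary TBS ether faster than the hindered anomeric TBS ether. The ionisation-resistant push–pull acetal survives.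

**Step 3**
- Reactants: 4; 5 mCPBA
- Product: 6, 7β,8β-epoxide
- Conditions: mCPBA (1.3 equiv), NaHCO3, CH2Cl2, 0 °C
- Reagents that add atoms: mCPBA, OOC(=O)c1cccc(Cl)c1
- Why: This is a Prilezhaev epoxidation. The C3=C4 enol ether is deactivated by the C4 ester, so only the trisubstituted C7=C8 alkene reacts. The peracid approaches from the convex face of the cis-fused bicycle, setting C7-O and C8-O on the β face.

**Step 4**
- Reactants: 6; 7 water
- Product: 8, 7β,8α,10-triol
- Conditions: 0.5 M aq. NaOH, THF, 0 → 25 °C
- Reagents that add atoms: water, O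
- Why: This is a Payne rearrangement followed by hydrolysis. The C10 alkoxide attacks C8 from the α face with inversion, giving an 8α,10-spiro-epoxide and a 7β-alkoxide whose configuration is retained. Hydroxide then opens the epoxide at the primary C10, so C8 ends up with α-OH and a β-CH2OH. This sets the C8 stereocentre, and C7 follows from Step 3.

**Step 5**
- Reactants: 8; 9 TBDPSCl
- Product: 10, 10-O-TBDPS ether
- Conditions: TBDPSCl (1.1 equiv), imidazole, DMF, 25 °C
- Reagents that add atoms: TBDPSCl, CC(C)(C)[Si](Cl)(c1ccccc1)c1ccccc1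
- Why: The bulky silyl chloride selects the primary C10-OH over the secondary C7-OH and tertiary C8-OH. TBDPS is a fluoride-removable group that survives the later selective TBS removal at C1.

**Step 6**
- Reactants: 10
- Product: 11, C11 allylic alcohol
- Conditions: DIBAL-H (4 equiv), CH2Cl2, −78 → −20 °C; Rochelle salt work-up
- Reagents that add atoms: none
- Why: DIBAL reduces the vinylogous-carbonate methyl ester to the allylic alcohol. The free C7/C8 hydroxyls only consume hydride, and no stereocentre changes.

**Step 7**
- Reactants: 11; 12 isovaleryl chloride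
- Product: 13, C11 isovalerate
- Conditions: iPrCH2COCl (1.2 equiv), pyridine, CH2Cl2, −20 → 0 °C
- Reagents that add atoms: isovaleryl chloride, CC(C)CC(=O)Cl
- Why: The unhindered primary allylic C11-OH acylates selectively at low temperature. The hindered C7-OH and the tertiary C8-OH do not react.

**Step 8**
- Reactants: 13; 14 acetic anhydride
- Product: 15, 7-OAc
- Conditions: Ac2O (1.5 equiv), pyridine, DMAP (cat.), CH2Cl2, 25 °C
- Reagents that add atoms: acetic anhydride, CC(=O)OC(C)=O
- Why: DMAP-catalysed acetylation of the secondary C7-OH proceeds with retention. The tertiary C8-OH is inert under these mild conditions. This step precedes any further hydride chemistry-free manipulation and follows the DIBAL step, which would have removed the acetate.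

**Step 9**
- Reactants: 15
- Product: 16, C1 lactol (crude, used at once)
- Conditions: HF·pyridine, pyridine, THF, 0 → 25 °C
- Reagents that add atoms: none
- Why: Buffered HF cleaves the anomeric TBS ether selectively. The primary TBDPS ether and all three esters survive. The lactol anomerises freely.

**Step 10**
- Reactants: 16; 12 isovaleryl chloride
- Product: 17, 1β-isovalerate
- Conditions: iPrCH2COCl (3 equiv), pyridine, DMAP (cat.), CH2Cl2, −20 → 0 °C
- Reagents that add atoms: isovaleryl chloride, CC(C)CC(=O)Cl
- Why: This is acylation of the rapidly equilibrating lactol. Curtin–Hammett control favours acylation of the less hindered β-alkoxide, and the β-acylal, trans to C8, is also the more stable anomer. This sets C1.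

**Step 11**
- Reactants: 17
- Product: 18, target
- Conditions: TBAF (3 equiv), AcOH (3 equiv), THF, 25 °C
- Reagents that add atoms: none
- Why: Fluoride removes the primary TBDPS ether. The AcOH buffer suppresses ester hydrolysis and cis-1,3 acyl migration from O7 to O10.

---

## Compound list

1 | genipin, methyl (1R,4aS,7aS)-1-hydroxy-7-(hydroxymethyl)-1,4a,5,7a-tetrahydrocyclopenta[c]pyran-4-carboxylate | COC(=O)C1=CO[C@@H](O)[C@@H]2C(CO)=CC[C@H]12 | starting material
2 | TBSCl | CC(C)(C)[Si](C)(C)Cl | starting material (reagent)
3 | 1β,10-bis-O-TBS genipin | COC(=O)C1=CO[C@@H](O[Si](C)(C)C(C)(C)C)[C@@H]2C(CO[Si](C)(C)C(C)(C)C)=CC[C@H]12 | intermediate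
4 | 1β-O-TBS genipin (10-OH) | COC(=O)C1=CO[C@@H](O[Si](C)(C)C(C)(C)C)[C@@H]2C(CO)=CC[C@H]12 | intermediate
5 | mCPBA | OOC(=O)c1cccc(Cl)c1 | starting material (reagent)
6 | 7β,8β-epoxy-10-ol (1-OTBS, 11-CO2Me) | COC(=O)C1=CO[C@@H](O[Si](C)(C)C(C)(C)C)[C@@H]2[C@@]3(CO)O[C@H]3C[C@H]12 | intermediate
7 | water | O | starting material (reagent)
8 | 7β,8α,10-triol (1-OTBS, 11-CO2Me) | COC(=O)C1=CO[C@@H](O[Si](C)(C)C(C)(C)C)[C@@H]2[C@@](O)(CO)[C@@H](O)C[C@H]12 | intermediate
9 | TBDPSCl | CC(C)(C)[Si](Cl)(c1ccccc1)c1ccccc1 | starting material (reagent)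
10 | 10-O-TBDPS, 1-O-TBS, 7β,8α-diol methyl ester | COC(=O)C1=CO[C@@H](O[Si](C)(C)C(C)(C)C)[C@@H]2[C@@](O)(CO[Si](c3ccccc3)(c3ccccc3)C(C)(C)C)[C@@H](O)C[C@H]12 | intermediate
11 | C11 allylic alcohol (after DIBAL) | OCC1=CO[C@@H](O[Si](C)(C)C(C)(C)C)[C@@H]2[C@@](O)(CO[Si](c3ccccc3)(c3ccccc3)C(C)(C)C)[C@@H](O)C[C@H]12 | intermediate
12 | isovaleryl chloride | CC(C)CC(=O)Cl | starting material (reagent)
13 | 11-O-isovalerate | CC(C)CC(=O)OCC1=CO[C@@H](O[Si](C)(C)C(C)(C)C)[C@@H]2[C@@](O)(CO[Si](c3ccccc3)(c3ccccc3)C(C)(C)C)[C@@H](O)C[C@H]12 | intermediate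
14 | acetic anhydride | CC(=O)OC(C)=O | starting material (reagent)
15 | 7β-OAc compound | CC(C)CC(=O)OCC1=CO[C@@H](O[Si](C)(C)C(C)(C)C)[C@@H]2[C@@](O)(CO[Si](c3ccccc3)(c3ccccc3)C(C)(C)C)[C@@H](OC(C)=O)C[C@H]12 | intermediate
16 | C1 lactol | CC(C)CC(=O)OCC1=CO[C@@H](O)[C@@H]2[C@@](O)(CO[Si](c3ccccc3)(c3ccccc3)C(C)(C)C)[C@@H](OC(C)=O)C[C@H]12 | intermediate
17 | 1β,11-bis-isovalerate, 10-OTBDPS | CC(C)CC(=O)OCC1=CO[C@@H](OC(=O)CC(C)C)[C@@H]2[C@@](O)(CO[Si](c3ccccc3)(c3ccccc3)C(C)(C)C)[C@@H](OC(C)=O)C[C@H]12 | intermediate
18 | target | CC(=O)O[C@H]1C[C@@H]2C(COC(=O)CC(C)C)=CO[C@@H](OC(=O)CC(C)C)[C@@H]2[C@@]1(O)CO | target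

**Total steps:** 11. **Longest linear sequence:** 11, from genipin.

## Three steps most likely to fail

1. **Step 4 (Payne hydrolysis, which also depends on β-face epoxidation in Step 3).** Competing hydrolysis of the C11 methyl ester, or the wrong epoxide face, would spoil the C7/C8 array.
   - Fallback: change the approach to intramolecular delivery of oxygen. Convert the C10-OH of epoxide 6 to its tert-butyl carbonate and treat with BF3·OEt2. This closes the 8α,10-cyclic carbonate with inversion at C8, and DIBAL in Step 6 then cleaves the carbonate and the ester together. The C10 silyl protection is then installed after that step.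
2. **Step 10 (lactol acylation).** The C11-CH2OR lactol is ring-chain labile and the anomer ratio is uncertain.
   - Fallback: skip the free lactol. Convert the anomeric TBS ether of 15 directly to the acylal with isovaleric anhydride and Sc(OTf)3 or TMSOTf, then separate anomers.
3. **Step 11 (final TBDPS removal).** The neopentyl-type primary TBDPS is slow to remove, and cis-1,3 acyl migration from O7 to O10 is possible.
   - Fallback: replace the TBDPS group in Step 5 with an 8,10-isopropylidene acetonide (2,2-dimethoxypropane, PPTS). Remove it at the end with aqueous AcOH, which avoids basic conditions. The competing 7,10-dioxane acetonide would need to be checked by NMR.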